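**Strategy.** Ring B (C5–C10) of the target carries, side by side, the quaternary C10, the C9 branch (C11) and the exocyclic C8=C17 methylene. This pattern is the imprint of a [4+2] union between a ring A 2-vinylcyclohexene (diene C10=C5–C6=C7) and an allenic ester, and the plan rests on that disconnection. In one operation the cycloaddition forms C9–C10 and C7–C8, closes ring B and sets C10 under control of the C2 oxygen. Its precursor is the (R)-4-silyloxy-2,6,6-trimethyl-1-vinylcyclohexene made from ketoisophorone. Afterwards C5 and C9 are set, C11 is homologated, the Z-enoate is attached by Negishi coupling, and C2 is inverted and acetylated.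

Key step: step 6

Remark: labdane numbering is used for all bicyclic compounds (C11 on C9, C17 on C8); α means trans and β cis to the C10 methyl; TBSO = tert-butyldimethylsilyloxy.
Assumption: the reductases of steps 1 and 2 are available as recombinant preparations; C6 of compounds 2–4 is erased in step 4, so only C4 of 3 has to be secured.

Step 1
Reactants: 1 ketoisophorone (2,6,6-trimethylcyclohex-2-ene-1,4-dione)
Product: 2 (6R)-levodione [(R)-2,2,6-trimethylcyclohexane-1,4-dione]
Conditions: ene-reductase OYE2 (old yellow enzyme of Saccharomyces cerevisiae), NADP+ (cat.), D-glucose, glucose dehydrogenase, phosphate buffer pH 7, 30 °C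
Reagents that add atoms: none
Why: Flavin-dependent ene-reductase (asymmetric biocatalytic conjugate reduction): hydride from the reduced flavin goes to the β-carbon and a proton to the methyl-bearing α-carbon of the enedione inside the enzyme pocket, which should set the (6R) centre and leave both ketones untouched.

Step 2
Reactants: 2 (6R)-levodione
Product: 3 (4R,6R)-actinol [(4R,6R)-4-hydroxy-2,2,6-trimethylcyclohexan-1-one]
Conditions: levodione reductase (Corynebacterium aquaticum), NAD+ (cat.), D-glucose, glucose dehydrogenase, phosphate buffer pH 7, 30 °C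
Reagents that add atoms: none
Why: Enzymatic asymmetric ketone reduction: the reductase accepts only the unhindered C4 carbonyl (C1 is flanked by three methyl groups) and delivers the NADH hydride to one face, which should set (4R), the centre that becomes C2 and steers the key step.

Step 3
Reactants: 3 (4R,6R)-actinol
Product: 4 (4R,6R)-4-[(tert-butyldimethylsilyl)oxy]-2,2,6-trimethylcyclohexan-1-one
Conditions: TBSCl, imidazole, DMF, 25 °C
Reagents that add atoms: tert-butyldimethylsilyl chloride, CC(C)(C)[Si](C)(C)Cl
Why: Imidazole-promoted silylation of the secondary alcohol (silyl ether formation) installs a robust spectator that survives Lewis acid, strong base and hydride and later anchors the ring A conformation.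

Step 4
Reactants: 4 (4R,6R)-4-[(tert-butyldimethylsilyl)oxy]-2,2,6-trimethylcyclohexan-1-one
Product: 6 (R)-4-[(tert-butyldimethylsilyl)oxy]-2,6,6-trimethylcyclohex-1-en-1-yl trifluoromethanesulfonate, via lithium enolate 5 (not isolated)
Conditions: LDA, THF, −78 to 0 °C; then PhNTf2, 0 to 25 °C; H2O
Reagents that add atoms: N-phenylbis(trifluoromethanesulfonimide), O=S(=O)(N(c1ccccc1)S(=O)(=O)C(F)(F)F)C(F)(F)F
Why: Enol triflate formation: C2 is quaternary, so LDA can enolise only towards C6, and O-sulfonylation of this single enolate by PhNTf2 fixes the tetrasubstituted C=C (the C6 centre is erased, and the γ-silyloxy group cannot undergo β-elimination).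

Step 5
Reactants: 6 (R)-4-[(tert-butyldimethylsilyl)oxy]-2,6,6-trimethylcyclohex-1-en-1-yl trifluoromethanesulfonate
Product: 7 (R)-tert-butyldimethyl[(3,5,5-trimethyl-4-vinylcyclohex-3-en-1-yl)oxy]silane
Conditions: tributyl(vinyl)stannane, Pd(PPh3)4 (5 mol %), LiCl, THF, 65 °C
Reagents that add atoms: tributyl(vinyl)stannane, C=C[Sn](CCCC)(CCCC)CCCC
Why: Stille coupling: oxidative addition of zerovalent palladium into the C–OTf bond (assisted by chloride), vinyl transfer from tin and reductive elimination should give the 1,3-diene without moving the ring double bond, as is routine for hindered cyclohexenyl triflates.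

Step 6
Reactants: 7 (R)-tert-butyldimethyl[(3,5,5-trimethyl-4-vinylcyclohex-3-en-1-yl)oxy]silane; 8 ethyl buta-2,3-dienoate
Product: 9 ethyl 2α-TBSO-12,13,14,15,16-pentanorlabda-5,8(17)-dien-11-oate (10β-methyl; both C9 epimers)
Conditions: 8 (1.5 equiv), EtAlCl2 (0.3 equiv), CH2Cl2, −40 to 0 °C
Reagents that add atoms: none
Why: The aluminium-bound ester lowers the LUMO of the ester-conjugated C=C of the allene, which then undergoes a concerted but asynchronous [4+2] cycloaddition with the s-cis diene C10=C5–C6=C7: the free vinyl terminus C7 bonds ahead to the central allene carbon and the tetrasubstituted terminus C10 to the ester-bearing carbon, so that C11 ends on C9 and the untouched distal allene C=C becomes the C8=C17 methylene. The closest known reaction type is the Diels–Alder reaction of 2-vinylcyclohex-1-enes with allenic and acetylenic esters. Ring B (C5–C10) is closed by this intermolecular cycloaddition, both new σ-bonds (C7–C8 and C9–C10) arising in the one bimolecular event and not through a separate exo or endo cyclisation. C10 is controlled by the C2 stereocentre: the equatorial silyloxy group locks the half-chair of ring A, the pseudoaxial C4 methyl then covers the face trans to the oxygen, and the dienophile should add cis to the silyloxy group (2α-O, 10β-methyl), while C9 forms without control and is reset in steps 7 and 9. The step needs regioselectivity (secured by the polarised allenoate and the unsubstituted C7 terminus), site selectivity for the conjugated allene bond (secured by Lewis acid activation of the ester) and face selectivity (secured by the C2/C4 relay at low temperature).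

Step 7
Reactants: 9 ethyl 2α-TBSO-12,13,14,15,16-pentanorlabda-5,8(17)-dien-11-oate
Product: 10 ethyl 2α-TBSO-12,13,14,15,16-pentanorlabda-5,8-dien-11-oate
Conditions: DBU (0.3 equiv), THF, 0 to 25 °C, stopped as soon as 9 is consumed
Reagents that add atoms: none
Why: Base-mediated prototropic isomerisation of a β,γ- to an α,β-unsaturated ester: DBU removes the C9 hydrogen next to the ester and reprotonation of the dienolate at C17 should give the tetrasubstituted conjugated C8=C9 ester, merging both C9 epimers into one compound, the weak amidine base and short exposure being chosen to leave the C7 hydrogens of 10 alone.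

Step 8
Reactants: 10 ethyl 2α-TBSO-12,13,14,15,16-pentanorlabda-5,8-dien-11-oate
Product: 11 ethyl 2α-TBSO-12,13,14,15,16-pentanorlabd-8-en-11-oate (5α-H)
Conditions: H2 (1 atm), Pd/C (10 %), EtOAc, 25 °C
Reagents that add atoms: none
Why: Heterogeneous catalytic hydrogenation: only the trisubstituted C5=C6 bond of the flat cyclohexa-1,4-diene should be reduced (the tetrasubstituted ester-conjugated C8=C9 bond is inert on Pd/C at 1 atm), with hydrogen delivered anti to the angular C10 methyl, which sets 5α-H and the trans ring fusion.

Step 9
Reactants: 11 ethyl 2α-TBSO-12,13,14,15,16-pentanorlabd-8-en-11-oate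
Product: 13 ethyl 2α-TBSO-12,13,14,15,16-pentanorlabd-8(17)-en-11-oate (5α-H; 9α-H), via lithium dienolate 12 (not isolated)
Conditions: LDA (1.3 equiv), THF, −78 °C; then AcOH, −78 °C
Reagents that add atoms: none
Why: Deconjugative kinetic protonation of an ester dienolate: LDA abstracts a proton from the C17 methyl, the γ-position syn to the ester carbonyl, and the exocyclic dienolate 12 is protonated at the α-carbon C9 from the α-face, anti to the axial C10 methyl, which should restore the C8=C17 methylene and set 9α-H (equatorial ester).

Step 10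
Reactants: 13 ethyl 2α-TBSO-12,13,14,15,16-pentanorlabd-8(17)-en-11-oate
Product: 14 2α-TBSO-12,13,14,15,16-pentanorlabd-8(17)-en-11-ol
Conditions: LiAlH4, Et2O, 0 °C; H2O
Reagents that add atoms: none
Why: Hydride reduction of the ester to the primary alcohol (LiAlH4 reduction), in which carbonyl addition is much faster than enolisation, so C9 and the β,γ-alkene should be retained.

Step 11
Reactants: 14 2α-TBSO-12,13,14,15,16-pentanorlabd-8(17)-en-11-ol
Product: 15 11-iodo-2α-TBSO-12,13,14,15,16-pentanorlabd-8(17)-ene
Conditions: I2, PPh3, imidazole, toluene, 25 to 60 °C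
Reagents that add atoms: iodine, II
Why: Appel-type iodination: the alcohol is activated as an alkoxyphosphonium ion and displaced by iodide in an SN2 step at the primary C11, which tolerates the β-branching, the silyl ether and the alkene.

Step 12
Reactants: 15 11-iodo-2α-TBSO-12,13,14,15,16-pentanorlabd-8(17)-ene
Product: 17 2α-TBSO-13,14,15,16-tetranorlabd-8(17)-en-12-ol, via alkyllithium 16 (not isolated)
Conditions: t-BuLi (2.1 equiv), Et2O–pentane, −78 °C; then CH2O (gas from cracked paraformaldehyde), −78 to 0 °C; H2O
Reagents that add atoms: formaldehyde (from paraformaldehyde), C=O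
Why: Iodine–lithium exchange followed by hydroxymethylation: two equivalents of t-BuLi convert the primary iodide irreversibly into the alkyllithium 16 (the second equivalent destroys t-BuI), which adds to monomeric formaldehyde and extends the chain by the carbon that becomes C12 without touching a stereocentre.

Step 13
Reactants: 17 2α-TBSO-13,14,15,16-tetranorlabd-8(17)-en-12-ol
Product: 18 12-iodo-2α-TBSO-13,14,15,16-tetranorlabd-8(17)-ene
Conditions: I2, PPh3, imidazole, CH2Cl2, 0 to 25 °C
Reagents that add atoms: iodine, II
Why: Second Appel-type iodination, now at the unhindered primary C12 alcohol, gives the iodide needed for zinc insertion.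

Step 14
Reactants: 19 ethyl but-2-ynoate
Product: 20 ethyl (Z)-3-iodobut-2-enoate
Conditions: NaI, AcOH, 110 °C
Reagents that add atoms: sodium iodide, [Na+].[I-]
Why: Hydroiodination of an ynoate: iodide adds in conjugate fashion to the β-carbon and the allenolate is protonated anti to it, so iodine and the ester should end up cis, i.e. the (Z)-β-iodoenoate.

Step 15
Reactants: 18 12-iodo-2α-TBSO-13,14,15,16-tetranorlabd-8(17)-ene; 20 ethyl (Z)-3-iodobut-2-enoate
Product: 22 ethyl (13Z)-2α-TBSO-labda-8(17),13-dien-15-oate, via alkylzinc iodide 21 (not isolated)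
Conditions: Zn dust (activated by 1,2-dibromoethane and TMSCl), THF, 40 °C; then 20, Pd(PPh3)4 (5 mol %), THF, 25 to 45 °C
Reagents that add atoms: none
Why: Negishi coupling: zinc inserts into the primary C–I bond to give 21, which transmetalates to the alkenylpalladium species formed by oxidative addition of zerovalent palladium into 20, and reductive elimination forms C12–C13 with retention of the alkene geometry, so C12 should stay cis to the ester (13Z) while ester, silyl ether and the C8=C17 alkene are tolerated.

Step 16
Reactants: 22 ethyl (13Z)-2α-TBSO-labda-8(17),13-dien-15-oate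
Product: 23 ethyl (13Z)-2α-hydroxylabda-8(17),13-dien-15-oate
Conditions: TBAF (Bu4NF), THF, 25 °C; H2O
Reagents that add atoms: none
Why: Fluoride-mediated desilylation (formation of the strong Si–F bond cleaves the Si–O bond), to which the ester and both alkenes are inert at room temperature.

Step 17
Reactants: 23 ethyl (13Z)-2α-hydroxylabda-8(17),13-dien-15-oate
Product: 24 ethyl (13Z)-2-oxolabda-8(17),13-dien-15-oate
Conditions: Dess–Martin periodinane, CH2Cl2, 25 °C
Reagents that add atoms: none
Why: Dess–Martin oxidation of the secondary alcohol under near-neutral conditions should spare the exocyclic alkene and the Z-enoate, and the C2 ketone has only methylene neighbours (C1, C3), so nothing can epimerise.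

Step 18
Reactants: 24 ethyl (13Z)-2-oxolabda-8(17),13-dien-15-oate
Product: 26 (13Z)-2β-hydroxylabda-8(17),13-dien-15-oic acid, via 2β-hydroxy ethyl ester 25 (not isolated)
Conditions: NaBH4, MeOH, 0 °C; then LiOH, THF–H2O, 45 °C; then 1 M HCl to pH 3
Reagents that add atoms: lithium hydroxide, [Li+].[OH-]
Why: Diastereoselective hydride reduction then saponification: the β-face of the C2 carbonyl is screened by the syn-axial C10 and C4β methyl groups, so borohydride should attack from the α-face and give the axial 2β-alcohol (net inversion at C2), after which LiOH hydrolyses the ethyl ester without affecting the 13Z double bond.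

Step 19
Reactants: 26 (13Z)-2β-hydroxylabda-8(17),13-dien-15-oic acid
Product: 28 (13Z)-2β-acetoxylabda-8(17),13-dien-15-oic acid (target), via mixed acetic anhydride 27 (not isolated)
Conditions: Ac2O, pyridine, DMAP (cat.), 25 to 40 °C; then H2O, 25 °C
Reagents that add atoms: acetic anhydride, CC(=O)OC(C)=O
Why: DMAP-catalysed acetylation (acyl transfer through the N-acetylpyridinium ion) should esterify the hindered axial 2β-hydroxyl, while the carboxyl group, converted in part into the mixed anhydride 27, is returned to the free acid on stirring with water.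

**Compound list**

1 | ketoisophorone (2,6,6-trimethylcyclohex-2-ene-1,4-dione) | CC1=CC(=O)CC(C)(C)C1=O | starting material
2 | (6R)-levodione, (R)-2,2,6-trimethylcyclohexane-1,4-dione | C[C@@H]1CC(=O)CC(C)(C)C1=O | intermediate
3 | (4R,6R)-actinol, (4R,6R)-4-hydroxy-2,2,6-trimethylcyclohexan-1-one | C[C@@H]1C[C@@H](O)CC(C)(C)C1=O | intermediate
4 | (4R,6R)-4-[(tert-butyldimethylsilyl)oxy]-2,2,6-trimethylcyclohexan-1-one | C[C@@H]1C[C@@H](O[Si](C)(C)C(C)(C)C)CC(C)(C)C1=O | intermediate
5 | lithium (R)-4-[(tert-butyldimethylsilyl)oxy]-2,6,6-trimethylcyclohex-1-en-1-olate | CC1=C([O-])C(C)(C)C[C@H](O[Si](C)(C)C(C)(C)C)C1.[Li+] | intermediate (not isolated)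
6 | (R)-4-[(tert-butyldimethylsilyl)oxy]-2,6,6-trimethylcyclohex-1-en-1-yl trifluoromethanesulfonate | CC1=C(OS(=O)(=O)C(F)(F)F)C(C)(C)C[C@H](O[Si](C)(C)C(C)(C)C)C1 | intermediate
7 | (R)-tert-butyldimethyl[(3,5,5-trimethyl-4-vinylcyclohex-3-en-1-yl)oxy]silane | C=CC1=C(C)C[C@@H](O[Si](C)(C)C(C)(C)C)CC1(C)C | intermediate
8 | ethyl buta-2,3-dienoate | C=C=CC(=O)OCC | starting material
9 | ethyl 2α-TBSO-12,13,14,15,16-pentanorlabda-5,8(17)-dien-11-oate (10β-methyl, C9 epimers) | C=C1CC=C2C(C)(C)C[C@H](O[Si](C)(C)C(C)(C)C)C[C@]2(C)C1C(=O)OCC | intermediate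
10 | ethyl 2α-TBSO-12,13,14,15,16-pentanorlabda-5,8-dien-11-oate | CCOC(=O)C1=C(C)CC=C2C(C)(C)C[C@H](O[Si](C)(C)C(C)(C)C)C[C@]12C | intermediate
11 | ethyl 2α-TBSO-12,13,14,15,16-pentanorlabd-8-en-11-oate (5α-H) | CCOC(=O)C1=C(C)CC[C@H]2C(C)(C)C[C@H](O[Si](C)(C)C(C)(C)C)C[C@]12C | intermediate
12 | lithium dienolate of 11 (C8=C17 and C9=C11 double bonds) | C=C1CC[C@H]2C(C)(C)C[C@H](O[Si](C)(C)C(C)(C)C)C[C@]2(C)C1=C([O-])OCC.[Li+] | intermediate (not isolated)
13 | ethyl 2α-TBSO-12,13,14,15,16-pentanorlabd-8(17)-en-11-oate (5α-H, 9α-H) | C=C1CC[C@H]2C(C)(C)C[C@H](O[Si](C)(C)C(C)(C)C)C[C@]2(C)[C@H]1C(=O)OCC | intermediate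
14 | 2α-TBSO-12,13,14,15,16-pentanorlabd-8(17)-en-11-ol | C=C1CC[C@H]2C(C)(C)C[C@H](O[Si](C)(C)C(C)(C)C)C[C@]2(C)[C@H]1CO | intermediate
15 | 11-iodo-2α-TBSO-12,13,14,15,16-pentanorlabd-8(17)-ene | C=C1CC[C@H]2C(C)(C)C[C@H](O[Si](C)(C)C(C)(C)C)C[C@]2(C)[C@H]1CI | intermediate
16 | [2α-TBSO-12,13,14,15,16-pentanorlabd-8(17)-en-11-yl]lithium | C=C1CC[C@H]2C(C)(C)C[C@H](O[Si](C)(C)C(C)(C)C)C[C@]2(C)[C@H]1C[Li] | intermediate (not isolated)
17 | 2α-TBSO-13,14,15,16-tetranorlabd-8(17)-en-12-ol | C=C1CC[C@H]2C(C)(C)C[C@H](O[Si](C)(C)C(C)(C)C)C[C@]2(C)[C@H]1CCO | intermediate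
18 | 12-iodo-2α-TBSO-13,14,15,16-tetranorlabd-8(17)-ene | C=C1CC[C@H]2C(C)(C)C[C@H](O[Si](C)(C)C(C)(C)C)C[C@]2(C)[C@H]1CCI | intermediate
19 | ethyl but-2-ynoate | CC#CC(=O)OCC | starting material
20 | ethyl (Z)-3-iodobut-2-enoate | C/C(I)=C/C(=O)OCC | intermediate
21 | [2α-TBSO-13,14,15,16-tetranorlabd-8(17)-en-12-yl]zinc iodide | C=C1CC[C@H]2C(C)(C)C[C@H](O[Si](C)(C)C(C)(C)C)C[C@]2(C)[C@H]1CC[Zn]I | intermediate (not isolated)
22 | ethyl (13Z)-2α-TBSO-labda-8(17),13-dien-15-oate | C=C1CC[C@H]2C(C)(C)C[C@H](O[Si](C)(C)C(C)(C)C)C[C@]2(C)[C@H]1CC/C(C)=C\C(=O)OCC | intermediate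
23 | ethyl (13Z)-2α-hydroxylabda-8(17),13-dien-15-oate | C=C1CC[C@H]2C(C)(C)C[C@H](O)C[C@]2(C)[C@H]1CC/C(C)=C\C(=O)OCC | intermediate
24 | ethyl (13Z)-2-oxolabda-8(17),13-dien-15-oate | C=C1CC[C@H]2C(C)(C)CC(=O)C[C@]2(C)[C@H]1CC/C(C)=C\C(=O)OCC | intermediate
25 | ethyl (13Z)-2β-hydroxylabda-8(17),13-dien-15-oate | C=C1CC[C@H]2C(C)(C)C[C@@H](O)C[C@]2(C)[C@H]1CC/C(C)=C\C(=O)OCC | intermediate (not isolated)
26 | (13Z)-2β-hydroxylabda-8(17),13-dien-15-oic acid | C=C1CC[C@H]2C(C)(C)C[C@@H](O)C[C@]2(C)[C@H]1CC/C(C)=C\C(=O)O | intermediate
27 | acetic (13Z)-2β-acetoxylabda-8(17),13-dien-15-oic anhydride | C=C1CC[C@H]2C(C)(C)C[C@@H](OC(C)=O)C[C@]2(C)[C@H]1CC/C(C)=C\C(=O)OC(C)=O | intermediate (not isolated)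
28 | (2R,5S,9S,10S,13Z)-2-acetoxylabda-8(17),13-dien-15-oic acid (2β-acetoxy) | C=C1CC[C@H]2C(C)(C)C[C@@H](OC(C)=O)C[C@]2(C)[C@H]1CC/C(C)=C\C(=O)O | target

**Step count and risk**

Total: 19 steps. Longest linear sequence: 18 steps (steps 1–13 and 15–19); step 14 is the one-step side branch that makes 20.

Step 6. What may go wrong: the hindered diene reaches its s-cis form slowly, so the aluminium-activated allene can be diverted into stepwise [2+2] addition at the vinyl group or into oligomerisation, and warming to force conversion erodes the face selectivity at C10. Fallback: the allene is replaced by the alkynoate 19 and the cycloaddition is run without Lewis acid (7 and 19, neat, BHT, 160 °C, sealed tube). Thermal conditions shut down the cationic [2+2] pathway, the alkynoate should add with the same orientation (C7 to the methyl-bearing carbon, C10 to the ester-bearing carbon), and the cyclohexa-1,4-diene ester 10 forms directly. The detour sets out from 7, returns at 10, bypasses step 7 and makes no compound outside the list (none, F0). The C10 epimers are diastereomers because of C2 and can be separated at 10, where C9 is no longer stereogenic.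

Step 7. What may go wrong: over-isomerisation; once 10 has formed, its doubly allylic C7 hydrogens can be removed as well, so that the double bonds drift on into 5,7- or 6,8-dienes and the substrate for the selective hydrogenation is lost. Fallback, setting out from 9 and returning at 11: both C=C bonds of 9 are hydrogenated (H2, 3 atm, Pd/C, EtOAc) to ethyl 2α-TBSO-12,13,14,15,16-pentanorlabdan-11-oate F1 (5α-H, mixture at C8 and C9). Its enolate (LDA, THF, −78 °C) is then selenenylated with PhSeBr to ethyl 9-(phenylselanyl)-2α-TBSO-12,13,14,15,16-pentanorlabdan-11-oate F2, and oxidation (H2O2, pyridine, CH2Cl2, 0 °C) triggers selenoxide syn-elimination towards C8, the only β-carbon that bears hydrogen. This should give 11 without any base-mediated proton shuffling; C8 epimers lacking a syn hydrogen would be lost.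

Step 9. What may go wrong: loss of site or face control in the deprotonation–protonation sequence; removal of a C7 hydrogen in place of a C17 hydrogen would lead to the endocyclic 7-ene, and protonation at C17 would only return 11. Fallback, setting out from 11 and returning at 13: photochemical deconjugation (254 nm, hexane, catalytic 1,2-dimethylimidazole). The excited enoate abstracts a γ-hydrogen through a six-membered transition state that only the C17 methyl, cis to the carbonyl across C8=C9, can reach, and the photodienol should ketonise at C9 from the open α-face to give 13. No compound outside the list is made (none, F0).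

**Further compounds**

F0 | step 6 | none | none
F1 | step 7 | ethyl 2α-TBSO-12,13,14,15,16-pentanorlabdan-11-oate (5α-H; mixture at C8 and C9) | CCOC(=O)C1C(C)CC[C@H]2C(C)(C)C[C@H](O[Si](C)(C)C(C)(C)C)C[C@]12C
F2 | step 7 | ethyl 9-(phenylselanyl)-2α-TBSO-12,13,14,15,16-pentanorlabdan-11-oate (mixture at C8 and C9) | CCOC(=O)C1([Se]c3ccccc3)C(C)CC[C@H]2C(C)(C)C[C@H](O[Si](C)(C)C(C)(C)C)C[C@]12C
F0 | step 9 | none | none
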